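How much of the substrate charged to this flask stood as self-condensation product at each asked time?

| flask | substrate | remark | time |
|---|---|---|---|
| spring | 0.13 M | run made earlier |  |
| noon | 0.30 M | run made earlier |  |
| flask | 0.20 M |  | 1.0 h |
- spring (time / min: self-condensation product / %, target / %): 6.00: 27.4, 0; 12.0: 42.8, 0.4; 20.0: 55.3, 0; 25.0: 61.1, 0; 30.0: 64.6, 0; 40.0: 71.7, 0.1
- noon (time / min: self-condensation product / %, target / %): 2.50: 27.7, 0.5; 8.00: 53.2, 0; 12.0: 63.3, 0.3; 20.0: 73.9, 0; 30.0: 81.8, 0.2; 40.0: 85.7, 1.0

(scatter of a reading: 0.5 percentage points)
1. amount of self-condensation product in percent of the substrate charged, at 6.0 min, 20 min, 40 min and 1.0 h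
- percentages count the substrate that a species holds: one self-condensation product counts as two

1. In both earlier runs the target readings stayed near zero. I therefore treated substrate pairing with substrate as the visible path, second order in substrate. Then the ratio of product to substrate left grows linearly, as κct, where κ is the rate constant, c the charge and t the time.

2. First round: the earliest spring reading, 27.4 % at 6.00 min, gave κ = 0.484 L mol⁻¹ min⁻¹.

3. Second round: I put κ back into the last readings. The spring run came out at 71.6 % against 71.7 % read, and the noon run at 85.3 % against 85.7 % read. I kept κ.

4. The clock is τ = 1/(κc), the time by which half of the charge has paired, the second-order half-life: 10.3 min for this flask. The noon clock, 6.89 min, was shorter than the flask's, and the spring clock, 15.9 min, longer.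

5. I took the flask as charged at once and climbed the rungs with x = (t/τ)/(1 + t/τ), where x is the product share. At 6.0 min, short of τ, I got 36.7 %. At 20 min, twice τ, I got 65.9 %. At 40 min I got 79.5 %, and at 1.0 h 85.3 %.

6. The forecast differed from my reckoning. It read the flask as “the substrate being fed evenly” and gave 0.2 %, 5.7 %, 28.4 % and 59.2 %.

The flask gave 36.6 %, 65.7 %, 79.1 % and 84.8 %, which lay with the clock's course, ending at 85.3 %. After 1.00 h the flask held 14.6 % substrate and 84.8 % product. The length of the run was the main reason that the product stopped there: the simulated run ten times as long reaches 97.2 %, which is 12 percentage points more. At 10.0 h the same τ gives 98.3 %, and that run holds 97.2 %.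

    substrate + 2 target → 3 target (k = 2.74 L² mol⁻² min⁻¹)
    substrate → target (k = 2.94 × 10⁻⁴ min⁻¹)
    target ⇌ isomer of the product (K = 0.520, k = 0.129 min⁻¹)
    2 substrate → self-condensation product (k = 0.241 L mol⁻¹ min⁻¹)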